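The runs are calculated on assumed constants; the scatter is artificial.

**Leftover first.** Reckon the leftover: the flask charges 0.150 M of coupling partner on 0.10 M of solid substrate, so solid substrate is the limiting reagent. At one partner per solid, 33.3% of the partner stays over.

| flask | solid substrate | coupling partner | remark | time |
|---|---|---|---|---|
| oak | 0.10 M | 0.075 M | run made earlier |  |
| alder | 0.10 M | 0.11 M | run made earlier |  |
| birch | 0.15 M | 0.15 M | run made earlier |  |
| flask | 0.10 M | 0.150 M |  | 6.0 h |
- oak (time / h: target / %): 0.500: 7; 0.833: 13; 1.33: 26; 2.00: 33; 3.00: 33; 5.00: 30
- alder (time / h: target / %): 0.500: 9; 0.833: 21; 1.33: 33; 2.00: 41; 3.00: 45; 5.00: 35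
- birch (time / h: target / %): 0.500: 7; 1.00: 23; 1.50: 30; 3.00: 39; 5.00: 32

(each reading ± 2 percentage points)
- solid, in amounts per volume of the solution: solid substrate
- the numbers in the tables scatter with a standard deviation of 2 percentage points
- at the start none of the solid substrate is in solution
1. time up to 6.0 h at which target stands highest
2. the amount of target, in percent of the solid substrate charged, at that time
3. the first time at which target reaches 33%, in the same percent

**Start rate.** Read the alder run from 0.500 h to 1.33 h: target gains 0.0289 M h⁻¹. Drawn back, that line reaches zero at 0.189 h, a lag read from scattered points. Scale the rate by the partner charge: the flask starts at 0.0394 M h⁻¹, so my reckoning reaches 33% at 1.03 h.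

**Limiting yield.** Two factors slow the gain. The solid factor falls towards zero, while the partner factor ends at the leftover. Target is also lost: the alder run drops from 45% to 35%. The oak and alder runs, each with a leftover, give a mean of 44.5%. This is the limiting yield, the peak target over the smaller charge. The birch run, without a leftover, reads lower at 39%. Let the gain fade evenly to zero at the peak, and the peak comes at 2.45 h.

**The forecast.** It says 52% at 2.5 h, and 33% at 1.1 h, noting “Only 0.10 M solid is available”. My peak lies 7.5 percentage points lower.

**The result.** The flask peaks at 47.7% at 2.25 h and reaches 33% at 1.01 h. That stands 3.2 points above the limiting yield.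

    starting material + coupling partner → intermediate + by-product (k = 0.00218 M⁻¹ s⁻¹)
    intermediate ⇌ target (K = 9.60, k = 9.61 × 10⁻⁴ s⁻¹)
    intermediate ⇌ isomer of the product (K = 2.10, k = 6.95 × 10⁻⁵ s⁻¹)
    solid substrate ⇌ starting material, rate k4*(cs4 - [starting material]) while solid is left; crystals form when [starting material] > cs4 (solubility = 0.100 M, k = 0.00115 s⁻¹)
    target + by-product → side product (k = 0.00123 M⁻¹ s⁻¹)

**Richer neighbour.** Take a neighbour flask charged with 0.25 M of solid substrate, with partner and time held. Partner is now the limiting reagent, so the limiting yield gives 26.7% of the solid charged, and the neighbour flask gives 25.7%. At 6.00 h, the neighbour flask keeps 1.4% of its partner and holds 39.8% of its solid charge as starting material.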